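**Retrosynthetic overview**
- The target is unmasked last from a tri-O-benzyl, mono-O-tosyl precursor.
- That precursor comes from a fully acyclic biaryl carrying two pentaol side chains. One acid-triggered operation closes the tetrahydrofuran on one arm and the aryltetralin on the other, and sets both benzylic stereocentres.
- The arm that stops at the ether is chosen by an aryl tosylate, which makes its benzyl ring too electron-poor for Friedel–Crafts attack.
- The biaryl bond is a Suzuki union of two aryl bromide pentaols. Each comes from a dianion aldol of a 2-benzylmalate diester with O-benzyl-5-bromovanillin, reduced in the same flask.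
- The 2-benzylmalates come from (S)-malic acid by Seebach dioxolanone alkylation. Ring order: no saturated ring exists before the key step; tetrahydrofurans form first on both arms, then the tetralin on one arm.

Assumption: the target is taken exactly as the SMILES is written (3-hydroxy-4-methoxybenzyl on the tetrahydrofuran half). Lithium enolates and carbocations are treated as reactive species and are not numbered. The benzylic carbinol carbon made in steps 8 and 11 is an epimer mixture, left undefined in the SMILES and erased in step 13.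

**Route**

Step 1
Reactants: 1 (S)-malic acid
Product: 2 cis-dioxolanone acetic acid
Conditions: t-BuCHO (1.5 eq), TsOH·H2O (5 mol %), H2SO4 (cat.), pentane, reflux (Dean–Stark); recrystallise
Reagents that add atoms: pivalaldehyde, CC(C)(C)C=O
Why: Reversible acid-catalysed acetalisation of the α-hydroxy acid (Seebach dioxolanone formation) closes the five-membered ring and gives the thermodynamic cis acetal (new acetal centre S), purified by crystallisation.

Step 2
Reactants: 3 isovanillyl alcohol
Product: 4 isovanillyl alcohol aryl tosylate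
Conditions: TsCl (1.05 eq), K2CO3 (1.5 eq), acetone, rt
Reagents that add atoms: 4-toluenesulfonyl chloride, Cc1ccc(cc1)S(Cl)(=O)=O
Why: The phenoxide is sulfonylated far faster than the neutral benzylic alcohol (chemoselective O-sulfonylation), installing the electron-withdrawing group that later switches off Friedel–Crafts reactivity of this ring; no stereocentre.

Step 3
Reactants: 4 isovanillyl alcohol aryl tosylate
Product: 5 3-tosyloxy-4-methoxybenzyl bromide
Conditions: PBr3 (0.4 eq), CH2Cl2, 0 °C
Reagents that add atoms: phosphorus tribromide, BrP(Br)Br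
Why: Standard PBr3 bromination of a primary benzylic alcohol; the aryl sulfonate is inert and no stereocentre is involved.

Step 4
Reactants: 6 4-benzyloxy-3-methoxybenzyl alcohol
Product: 7 4-benzyloxy-3-methoxybenzyl bromide
Conditions: PBr3 (0.4 eq), Et2O, 0 °C; use fresh
Reagents that add atoms: phosphorus tribromide, BrP(Br)Br
Why: PBr3 bromination of a primary benzylic alcohol; the aryl benzyl ether is inert and no stereocentre is involved.

Step 5
Reactants: 8 5-bromovanillin
Product: 9 O-benzyl-5-bromovanillin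
Conditions: BnBr (1.1 eq), K2CO3 (1.5 eq), DMF, 60 °C
Reagents that add atoms: benzyl bromide, BrCc1ccccc1
Why: Williamson etherification of the phenoxide; the aldehyde and aryl bromide are untouched and no stereocentre is involved.

Step 6
Reactants: 2 cis-dioxolanone acetic acid; 5 3-tosyloxy-4-methoxybenzyl bromide
Product: 10 A-series benzylated dioxolanone acid
Conditions: LiHMDS (2.1 eq), THF, −78 °C; 5 (1.1 eq), −78 → −30 °C; aq HCl
Reagents that add atoms: none
Why: Seebach self-regeneration of stereocentres: the dilithio carboxylate–enolate is benzylated trans to the tert-butyl group, so the benzyl takes the place of the former hydrogen (retention) and the quaternary carbinol carbon is set as S; the aryl tosylate has no acidic hydrogen and survives.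

Step 7
Reactants: 10 A-series benzylated dioxolanone acid
Product: 11 A-series diisopropyl 2-benzylmalate
Conditions: i-PrOH, H2SO4 (cat.), reflux, 3 Å MS (Soxhlet)
Reagents that add atoms: propan-2-ol, CC(C)O
Why: Acid-catalysed alcoholysis of the acetal ester plus Fischer esterification opens the auxiliary without touching the non-epimerisable quaternary centre; the bulky isopropyl esters are chosen to reinforce the facial bias of the next step.

Step 8
Reactants: 11 A-series diisopropyl 2-benzylmalate; 9 O-benzyl-5-bromovanillin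
Product: 13 A-series pentaol bromide, via aldol adduct 12 (not isolated)
Conditions: LiHMDS (2.3 eq), THF, −78 → −30 → −78 °C; 9 (1.05 eq), −78 °C, 1 h; AcOH (2.5 eq), −78 °C; LiBH4 (10 eq), MeOH (10 eq), −78 → 45 °C
Reagents that add atoms: none
Why: Fráter–Seebach-type hydroxyalkylation: the lithium-chelated alkoxide–enolate dianion adds to the aldehyde on the face anti to the C2 ester, which the same lithium holds over the other face (sets C3 as R; the carbinol carbon forms unselectively and is erased in step 13), and LiBH4 then reduces both esters in the same flask before retro-aldol or epimerisation can occur, leaving ArBr, ArOTs and the benzyl ether intact.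

Step 9
Reactants: 2 cis-dioxolanone acetic acid; 7 4-benzyloxy-3-methoxybenzyl bromide
Product: 14 B-series benzylated dioxolanone acid
Conditions: LiHMDS (2.1 eq), THF, −78 °C; 7 (1.1 eq), −78 → −30 °C; aq HCl
Reagents that add atoms: none
Why: Same Seebach self-regeneration-of-stereocentres alkylation as step 6: attack trans to tert-butyl with overall retention gives the quaternary S centre.

Step 10
Reactants: 14 B-series benzylated dioxolanone acid
Product: 15 B-series diisopropyl 2-benzylmalate
Conditions: i-PrOH, H2SO4 (cat.), reflux, 3 Å MS (Soxhlet)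
Reagents that add atoms: propan-2-ol, CC(C)O
Why: Acid-catalysed acetal alcoholysis and Fischer esterification as in step 7; the aryl benzyl ether tolerates catalytic acid and the quaternary centre cannot epimerise.

Step 11
Reactants: 15 B-series diisopropyl 2-benzylmalate; 9 O-benzyl-5-bromovanillin
Product: 17 B-series pentaol bromide, via aldol adduct 16 (not isolated)
Conditions: LiHMDS (2.3 eq), THF, −78 → −30 → −78 °C; 9 (1.05 eq), −78 °C, 1 h; AcOH (2.5 eq), −78 °C; LiBH4 (10 eq), MeOH (10 eq), −78 → 45 °C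
Reagents that add atoms: none
Why: Same Fráter–Seebach-type dianion aldol and in-flask LiBH4 reduction as step 8: C3 is set as R by attack anti to the chelated C2 ester and the carbinol mixture is inconsequential.

Step 12
Reactants: 17 B-series pentaol bromide; 13 A-series pentaol bromide
Product: 19 biaryl bis-pentaol, via arylboronate 18 (not isolated)
Conditions: 17 (1.1 eq), B2pin2 (1.1 eq), KOAc (3 eq), Pd(dppf)Cl2 (5 mol %), dioxane, 90 °C; then 13 (1.0 eq), 2 M aq K3PO4 (4 eq), 85 °C
Reagents that add atoms: bis(pinacolato)diboron, CC1(C)OB(OC1(C)C)B1OC(C)(C)C(C)(C)O1 (its boryl group is carried by 18 only and is lost again on coupling)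
Why: One-pot Miyaura borylation and Suzuki–Miyaura cross-coupling: only 17 is present during borylation so the cross-product is the only biaryl, Pd(dppf) inserts into C–Br but not into the aryl tosylate, free hydroxyls are tolerated, and no stereocentre is touched (the biaryl axis rotates freely).

Step 13
Reactants: 19 biaryl bis-pentaol
Product: 21 tri-O-benzyl mono-O-tosyl target, via bis-tetrahydrofuran 20 (not isolated)
Conditions: TsOH·H2O (20 mol %), CH2Cl2/HFIP 4:1 (0.005 M), 0 °C → rt
Reagents that add atoms: none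
Why: Proposed new method: both benzylic alcohols ionise to 4-benzyloxybenzyl cations that are first captured reversibly by the primary hydroxyl of the neighbouring 1,2-diol (5-ring ether, giving 20); on the arm with the 4-benzyloxy-3-methoxybenzyl ring the re-formed cation then undergoes irreversible six-ring Friedel–Crafts attack para to OMe through a chair-like transition state with the aryl pseudo-equatorial (1,2-trans, new C–aryl centre S), while on the other arm the tosyloxy ring is too electron-poor to attack and the ether equilibrates to the more stable 2,3-trans tetrahydrofuran (new O–CH(Ar) centre S); the closest known reaction types are acid-catalysed dehydrative cycloetherification of benzylic alcohols and the acid-induced tetrahydrofuran-to-aryltetralin (olivil to cycloolivil type) Friedel–Crafts rearrangement.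

Step 14
Reactants: 21 tri-O-benzyl mono-O-tosyl target
Product: 22 tri-O-benzyl target
Conditions: KOH (10 eq), MeOH/THF/H2O 4:2:1, 65 °C, N2; AcOH to pH 6
Reagents that add atoms: none
Why: Hydroxide attacks sulfur of the aryl sulfonate (sulfonate ester hydrolysis) and frees the phenol; benzyl ethers, the cyclic ether and the alcohols are base-stable and no stereocentre is α to a carbonyl.

Step 15
Reactants: 22 tri-O-benzyl target
Product: 23 CNP0252244.1
Conditions: H2 (1 atm), 10 % Pd/C, EtOAc/MeOH 1:1, rt; stop after 3 eq H2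
Reagents that add atoms: none
Why: Catalytic hydrogenolysis of the three aryl benzyl ethers under neutral conditions, where the benzylic C–O bond of the tetrahydrofuran is cleaved much more slowly; no stereocentre changes.

**Compound list**

1 | (S)-malic acid, (2S)-2-hydroxybutanedioic acid | OC(=O)C[C@H](O)C(=O)O | starting material
2 | 2-[(2S,4S)-2-tert-butyl-5-oxo-1,3-dioxolan-4-yl]acetic acid (cis) | CC(C)(C)[C@H]1O[C@@H](CC(=O)O)C(=O)O1 | intermediate
3 | isovanillyl alcohol, 5-(hydroxymethyl)-2-methoxyphenol | COc1ccc(CO)cc1O | starting material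
4 | 5-(hydroxymethyl)-2-methoxyphenyl 4-methylbenzenesulfonate | COc1ccc(CO)cc1OS(=O)(=O)c1ccc(C)cc1 | intermediate
5 | 5-(bromomethyl)-2-methoxyphenyl 4-methylbenzenesulfonate | COc1ccc(CBr)cc1OS(=O)(=O)c1ccc(C)cc1 | intermediate
6 | [4-(benzyloxy)-3-methoxyphenyl]methanol | COc1cc(CO)ccc1OCc1ccccc1 | starting material
7 | 1-(benzyloxy)-4-(bromomethyl)-2-methoxybenzene | COc1cc(CBr)ccc1OCc1ccccc1 | intermediate
8 | 5-bromovanillin, 3-bromo-4-hydroxy-5-methoxybenzaldehyde | COc1cc(C=O)cc(Br)c1O | starting material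
9 | 4-(benzyloxy)-3-bromo-5-methoxybenzaldehyde | COc1cc(C=O)cc(Br)c1OCc1ccccc1 | intermediate
10 | 2-[(2S,4S)-2-tert-butyl-4-{[4-methoxy-3-(tosyloxy)phenyl]methyl}-5-oxo-1,3-dioxolan-4-yl]acetic acid | CC(C)(C)[C@H]1O[C@](CC(=O)O)(Cc2ccc(OC)c(OS(=O)(=O)c3ccc(C)cc3)c2)C(=O)O1 | intermediate
11 | dipropan-2-yl (2S)-2-hydroxy-2-{[4-methoxy-3-(tosyloxy)phenyl]methyl}butanedioate | CC(C)OC(=O)C[C@@](O)(Cc1ccc(OC)c(OS(=O)(=O)c2ccc(C)cc2)c1)C(=O)OC(C)C | intermediate
12 | dipropan-2-yl (2S,3R)-3-{[4-(benzyloxy)-3-bromo-5-methoxyphenyl](hydroxy)methyl}-2-hydroxy-2-{[4-methoxy-3-(tosyloxy)phenyl]methyl}butanedioate, both carbinol epimers | COc1ccc(C[C@@](O)(C(=O)OC(C)C)[C@H](C(=O)OC(C)C)C(O)c2cc(OC)c(OCc3ccccc3)c(Br)c2)cc1OS(=O)(=O)c1ccc(C)cc1 | intermediate (not isolated)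
13 | (2S,3R)-3-{[4-(benzyloxy)-3-bromo-5-methoxyphenyl](hydroxy)methyl}-2-{[4-methoxy-3-(tosyloxy)phenyl]methyl}butane-1,2,4-triol, both carbinol epimers | COc1ccc(C[C@@](O)(CO)[C@H](CO)C(O)c2cc(OC)c(OCc3ccccc3)c(Br)c2)cc1OS(=O)(=O)c1ccc(C)cc1 | intermediate
14 | 2-[(2S,4S)-4-{[4-(benzyloxy)-3-methoxyphenyl]methyl}-2-tert-butyl-5-oxo-1,3-dioxolan-4-yl]acetic acid | CC(C)(C)[C@H]1O[C@](CC(=O)O)(Cc2ccc(OCc3ccccc3)c(OC)c2)C(=O)O1 | intermediate
15 | dipropan-2-yl (2S)-2-{[4-(benzyloxy)-3-methoxyphenyl]methyl}-2-hydroxybutanedioate | CC(C)OC(=O)C[C@@](O)(Cc1ccc(OCc2ccccc2)c(OC)c1)C(=O)OC(C)C | intermediate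
16 | dipropan-2-yl (2S,3R)-3-{[4-(benzyloxy)-3-bromo-5-methoxyphenyl](hydroxy)methyl}-2-{[4-(benzyloxy)-3-methoxyphenyl]methyl}-2-hydroxybutanedioate, both carbinol epimers | COc1cc(C[C@@](O)(C(=O)OC(C)C)[C@H](C(=O)OC(C)C)C(O)c2cc(OC)c(OCc3ccccc3)c(Br)c2)ccc1OCc1ccccc1 | intermediate (not isolated)
17 | (2S,3R)-3-{[4-(benzyloxy)-3-bromo-5-methoxyphenyl](hydroxy)methyl}-2-{[4-(benzyloxy)-3-methoxyphenyl]methyl}butane-1,2,4-triol, both carbinol epimers | COc1cc(C[C@@](O)(CO)[C@H](CO)C(O)c2cc(OC)c(OCc3ccccc3)c(Br)c2)ccc1OCc1ccccc1 | intermediate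
18 | pinacol arylboronate of 17 (Bpin in place of Br) | COc1cc(C[C@@](O)(CO)[C@H](CO)C(O)c2cc(OC)c(OCc3ccccc3)c(B3OC(C)(C)C(C)(C)O3)c2)ccc1OCc1ccccc1 | intermediate (not isolated)
19 | unsymmetrical 6,6'-bis(benzyloxy)-5,5'-dimethoxybiphenyl with the pentaol chain of 13 at C3 and the pentaol chain of 17 at C3' (both chains 2S,3R; carbinol carbons epimeric) | COc1ccc(C[C@@](O)(CO)[C@H](CO)C(O)c2cc(OC)c(OCc3ccccc3)c(-c3cc(C(O)[C@@H](CO)[C@](O)(CO)Cc4ccc(OCc5ccccc5)c(OC)c4)cc(OC)c3OCc3ccccc3)c2)cc1OS(=O)(=O)c1ccc(C)cc1 | intermediate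
20 | bis-tetrahydrofuran: both arms closed to (2S,3R,4S)-2-aryl-4-benzyl-4-hydroxy-3-(hydroxymethyl)oxolanes | COc1ccc(C[C@@]2(O)CO[C@H](c3cc(OC)c(OCc4ccccc4)c(-c4cc([C@H]5OC[C@](O)(Cc6ccc(OCc7ccccc7)c(OC)c6)[C@@H]5CO)cc(OC)c4OCc4ccccc4)c3)[C@H]2CO)cc1OS(=O)(=O)c1ccc(C)cc1 | intermediate (not isolated)
21 | target with both biaryl phenols and the tetralin phenol as benzyl ethers and the 3-hydroxy-4-methoxybenzyl phenol as tosylate | COc1ccc(C[C@@]2(O)CO[C@H](c3cc(OC)c(OCc4ccccc4)c(-c4cc([C@H]5c6cc(OCc7ccccc7)c(OC)cc6C[C@@](O)(CO)[C@@H]5CO)cc(OC)c4OCc4ccccc4)c3)[C@H]2CO)cc1OS(=O)(=O)c1ccc(C)cc1 | intermediate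
22 | target with both biaryl phenols and the tetralin phenol as benzyl ethers | COc1ccc(C[C@@]2(O)CO[C@H](c3cc(OC)c(OCc4ccccc4)c(-c4cc([C@H]5c6cc(OCc7ccccc7)c(OC)cc6C[C@@](O)(CO)[C@@H]5CO)cc(OC)c4OCc4ccccc4)c3)[C@H]2CO)cc1O | intermediate
23 | CNP0252244.1: 5,5'-linked biaryl of a (2S,3R,4S)-oxolane (olivil-type) half and a (1S,2S,3S)-aryltetralin (cycloolivil-type) half | COc1ccc(C[C@@]2(O)CO[C@H](c3cc(OC)c(O)c(-c4cc([C@H]5c6cc(O)c(OC)cc6C[C@@](O)(CO)[C@@H]5CO)cc(OC)c4O)c3)[C@H]2CO)cc1O | target

**Count and risks**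

Total steps: 15. Longest linear sequence: 9 (steps 2, 3, 6, 7, 8, 12, 13, 14, 15).

Most likely to fail:

1. Step 13 (divergent double cyclisation). Risks are incomplete discrimination between the two arms, C3 epimerisation through a styrene, and partial loss of benzyl ethers in HFIP. Fallback, from 13 and 17 back to 21: the rings are made one at a time on the monomers and the biaryl bond is made last. 13 alone is closed with CSA (10 mol %) in CH2Cl2 at 0 °C to the tetrahydrofuran bromide F1. 17 alone is closed with TFA in CH2Cl2 to the aryltetralin bromide F2. F2 is borylated in the flask (B2pin2, KOAc, Pd(dppf)Cl2) to the pinacol boronate F3 and coupled with F1 under the aqueous K3PO4 conditions of step 12 to give 21.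

2. Step 8, and its twin step 11 (dianion aldol on a tertiary alkoxide). The facial selectivity at C3 rests on a chelation argument and on analogy with alkylations of such dianions. A minor C3 epimer would be easiest to remove after step 13, once the carbinol mixture has converged. Fallback, from 11 back to 13: the stereocontrol is moved into a rigid ring. The α-hydroxy ester of 11 is reduced selectively (BH3·SMe2, 5 mol % NaBH4, THF) and the diol ester lactonised (TsOH cat.) to the β-hydroxy-β-benzyl-γ-butyrolactone F4. Its dianion (LDA 2.2 eq, THF, −78 °C) is condensed with 9 to the aldol lactone F5; the five-membered enolate is attacked trans to the benzyl group on the adjacent quaternary carbon, which gives the same C3 configuration. LiBH4 reduction of F5 gives 13. In the B series the same detour runs from 15 through lactone F6 and aldol lactone F7 back to 17.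

3. Step 12 (Suzuki coupling of two hindered, unprotected pentaols). Boron may be sequestered by the diols, and protodeboronation or homocoupling may compete. Fallback, from 9 (with 11 and 15) back to 19, replacing steps 8, 11 and 12: the biaryl is made first. 9 is homocoupled in one pot (B2pin2 0.55 eq, Pd(dppf)Cl2, K3PO4, dioxane/H2O, 90 °C) through the boronate aldehyde F8 to the symmetrical dialdehyde F9. A 1:1 mixture of the dianions of 11 and 15 is added to F9 at −78 °C and the mixed bis-aldol tetraester F10 is reduced in the flask with LiBH4 to 19. The cross-product is at most 50 % and is separated from the two symmetrical bis-adducts, which differ from it in tosylate count and polarity.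

**Further compounds**

F1 | step 13 | 5-{[(3S,4R,5S)-5-[4-(benzyloxy)-3-bromo-5-methoxyphenyl]-3-hydroxy-4-(hydroxymethyl)oxolan-3-yl]methyl}-2-methoxyphenyl 4-methylbenzenesulfonate | COc1ccc(C[C@@]2(O)CO[C@H](c3cc(OC)c(OCc4ccccc4)c(Br)c3)[C@H]2CO)cc1OS(=O)(=O)c1ccc(C)cc1
F2 | step 13 | (2S,3S,4S)-6-(benzyloxy)-4-[4-(benzyloxy)-3-bromo-5-methoxyphenyl]-2,3-bis(hydroxymethyl)-7-methoxy-1,2,3,4-tetrahydronaphthalen-2-ol | COc1cc(cc(Br)c1OCc1ccccc1)[C@H]1c2cc(OCc3ccccc3)c(OC)cc2C[C@@](O)(CO)[C@@H]1CO
F3 | step 13 | pinacol arylboronate of F2 (Bpin in place of Br) | COc1cc(cc(B2OC(C)(C)C(C)(C)O2)c1OCc1ccccc1)[C@H]1c2cc(OCc3ccccc3)c(OC)cc2C[C@@](O)(CO)[C@@H]1CO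
F4 | step 8 | (4S)-4-hydroxy-4-{[4-methoxy-3-(tosyloxy)phenyl]methyl}oxolan-2-one | COc1ccc(C[C@@]2(O)COC(=O)C2)cc1OS(=O)(=O)c1ccc(C)cc1
F5 | step 8 | (3R,4S)-3-{[4-(benzyloxy)-3-bromo-5-methoxyphenyl](hydroxy)methyl}-4-hydroxy-4-{[4-methoxy-3-(tosyloxy)phenyl]methyl}oxolan-2-one, both carbinol epimers | COc1ccc(C[C@@]2(O)COC(=O)[C@@H]2C(O)c2cc(OC)c(OCc3ccccc3)c(Br)c2)cc1OS(=O)(=O)c1ccc(C)cc1
F6 | step 11 | (4S)-4-{[4-(benzyloxy)-3-methoxyphenyl]methyl}-4-hydroxyoxolan-2-one | COc1cc(C[C@@]2(O)COC(=O)C2)ccc1OCc1ccccc1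
F7 | step 11 | (3R,4S)-3-{[4-(benzyloxy)-3-bromo-5-methoxyphenyl](hydroxy)methyl}-4-{[4-(benzyloxy)-3-methoxyphenyl]methyl}-4-hydroxyoxolan-2-one, both carbinol epimers | COc1cc(C[C@@]2(O)COC(=O)[C@@H]2C(O)c2cc(OC)c(OCc3ccccc3)c(Br)c2)ccc1OCc1ccccc1
F8 | step 12 | 4-(benzyloxy)-3-methoxy-5-(4,4,5,5-tetramethyl-1,3,2-dioxaborolan-2-yl)benzaldehyde | COc1cc(C=O)cc(B2OC(C)(C)C(C)(C)O2)c1OCc1ccccc1
F9 | step 12 | 6,6'-bis(benzyloxy)-5,5'-dimethoxybiphenyl-3,3'-dicarbaldehyde | COc1cc(C=O)cc(-c2cc(C=O)cc(OC)c2OCc2ccccc2)c1OCc1ccccc1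
F10 | step 12 | mixed bis-aldol tetraisopropyl ester: 19 with each of the four CH2OH groups replaced by CO2-i-Pr | COc1ccc(C[C@@](O)(C(=O)OC(C)C)[C@H](C(=O)OC(C)C)C(O)c2cc(OC)c(OCc3ccccc3)c(-c3cc(C(O)[C@@H](C(=O)OC(C)C)[C@](O)(C(=O)OC(C)C)Cc4ccc(OCc5ccccc5)c(OC)c4)cc(OC)c3OCc3ccccc3)c2)cc1OS(=O)(=O)c1ccc(C)cc1
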